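The chroman is disconnected at the O1–C2 bond of its dihydropyran ring. C2 is a tertiary allylic ether carbon next to the C1'=C2' alkene, the hallmark of an oxypalladation/β-hydride elimination. The key step is therefore an enantioselective Wacker-type cyclisation of an open-chain o-homoallylphenol that carries a skipped (3E,6E)-diene. One operation closes the pyran ring (the last ring formed), sets the C2 quaternary stereocentre under ligand control and dehydrogenates the chain to the conjugated (1E,3E)-diene. The precursor is assembled from two alkynes, made from 6-hydroxydihydrocoumarin and dihydro-β-ionone, by zirconium-catalysed carboalumination and alkenylalane–allyl chloride coupling.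

Key step: step 8

Remarks and assumptions:
- Chroman locants (O1, C2, C3, C4, C4a, C8a) and side-chain locants C1'–C6' are used for the corresponding atoms of the open-chain intermediates as well.
- Compounds 1 and 6 are taken as catalogue chemicals.
- The sense of induction of the BOXAX ligand is assigned by analogy with Wacker-type cyclisations of o-alkenylphenols; if a pilot run showed the opposite sense, the mirror-image ligand would be used.
- Conjugate bases and ate complexes of numbered compounds (enolates, phenoxides, acetylides, aluminates) and catalytic organopalladium species are not numbered separately.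
- (R,R)-Bn-BOXAX is (R)-2,2'-bis[(4R)-4-benzyl-4,5-dihydro-1,3-oxazol-2-yl]-1,1'-binaphthalene.

Step 1
Reactants: 1 6-hydroxy-3,4-dihydro-2H-chromen-2-one
Product: 2 6-[tri(propan-2-yl)silyloxy]-3,4-dihydro-2H-chromen-2-one
Conditions: i-Pr3SiCl, imidazole, DMF, rt
Reagents that add atoms: chlorotri(propan-2-yl)silane, CC(C)[Si](Cl)(C(C)C)C(C)C
Why: Imidazole-promoted O-silylation of the phenol gives a bulky aryl silyl ether that should tolerate the hydride, basic methanol, organoaluminium and oxidative palladium steps ahead and be cleaved by fluoride at the end.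

Step 2
Reactants: 2 6-[tri(propan-2-yl)silyloxy]-3,4-dihydro-2H-chromen-2-one
Product: 3 6-[tri(propan-2-yl)silyloxy]-3,4-dihydro-2H-chromen-2-ol (lactol)
Conditions: i-Bu2AlH (1.1 equiv), CH2Cl2, −78 °C; aq. KNaC4H4O6 (potassium sodium tartrate) work-up
Reagents that add atoms: none
Why: Partial reduction of the aryl lactone with i-Bu2AlH should stop at the lactol because the tetrahedral aluminium hemiacetal is stable at −78 °C and collapses only on work-up.

Step 3
Reactants: 3 6-[tri(propan-2-yl)silyloxy]-3,4-dihydro-2H-chromen-2-ol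
Product: 5 2-(but-3-yn-1-yl)-4-[tri(propan-2-yl)silyloxy]phenol, via hydroxy aldehyde 4 (not isolated)
Conditions: dimethyl (1-diazo-2-oxopropyl)phosphonate (1.3 equiv), K2CO3 (2.5 equiv), MeOH, 0 °C → rt
Reagents that add atoms: dimethyl (1-diazo-2-oxopropyl)phosphonate, CC(=O)C(=[N+]=[N-])P(=O)(OC)OC
Why: Seyferth–Gilbert homologation in the Ohira–Bestmann variant, in which base opens the lactol to the phenoxide aldehyde 4 and the diazomethylphosphonate anion converts it via a diazoalkene and an alkylidene carbene 1,2-hydrogen shift into the terminal alkyne, the former lactone carbon becoming the future C2.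

Step 4
Reactants: 6 4-(2,6,6-trimethylcyclohex-1-en-1-yl)butan-2-one (dihydro-β-ionone)
Product: 8 2-(but-3-yn-1-yl)-1,3,3-trimethylcyclohex-1-ene, via enol phosphate 7 (not isolated)
Conditions: LiN(i-Pr)2 (1.05 equiv), THF, −78 °C; ClP(O)(OEt)2, −78 °C → rt; LiN(i-Pr)2 (2.3 equiv), −78 °C → rt; H2O
Reagents that add atoms: none
Why: Kinetic deprotonation at the methyl group, O-phosphorylation to the terminal enol phosphate and amide-induced β-elimination with deprotonation of the alkyne (enol phosphate route from a methyl ketone to a terminal alkyne) should drive the sequence to the acetylide.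

Step 5
Reactants: 8 2-(but-3-yn-1-yl)-1,3,3-trimethylcyclohex-1-ene
Product: 10 (2E)-3-methyl-5-(2,6,6-trimethylcyclohex-1-en-1-yl)pent-2-en-1-ol, via alkenylalane 9 (not isolated)
Conditions: AlMe3 (2.5 equiv), Cp2ZrCl2 (0.25 equiv), CH2Cl2, 0 °C → rt; then n-BuLi, THF, −78 → 0 °C; (CH2O)n, rt
Reagents that add atoms: trimethylaluminium, C[Al](C)C; paraformaldehyde (as formaldehyde), C=O
Why: Negishi zirconium-catalysed carboalumination adds methyl and aluminium syn across the terminal alkyne (methyl to the internal carbon), fixing the E trisubstituted alkene that becomes C3'=C4', and the derived aluminate is hydroxymethylated by formaldehyde with retention.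

Step 6
Reactants: 10 (2E)-3-methyl-5-(2,6,6-trimethylcyclohex-1-en-1-yl)pent-2-en-1-ol
Product: 12 2-[(3E)-5-chloro-3-methylpent-3-en-1-yl]-1,3,3-trimethylcyclohex-1-ene, via allylic mesylate 11 (not isolated)
Conditions: MsCl, LiCl, 2,4,6-collidine, DMF, 0 °C
Reagents that add atoms: lithium chloride, [Li+].[Cl-]
Why: In this Collington–Meyers chlorination the primary allylic mesylate formed in situ should be displaced by chloride in an SN2 manner, without allylic transposition or loss of the E geometry.

Step 7
Reactants: 5 2-(but-3-yn-1-yl)-4-[tri(propan-2-yl)silyloxy]phenol; 12 2-[(3E)-5-chloro-3-methylpent-3-en-1-yl]-1,3,3-trimethylcyclohex-1-ene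
Product: 14 2-[(3E,6E)-3,7-dimethyl-9-(2,6,6-trimethylcyclohex-1-en-1-yl)nona-3,6-dien-1-yl]-4-[tri(propan-2-yl)silyloxy]phenol, via alkenylalane 13 (not isolated)
Conditions: AlMe3 (3.2 equiv), Cp2ZrCl2 (0.3 equiv), CH2Cl2, 0 °C → rt; volatiles removed; 12, Pd(PPh3)4 (5 mol%), THF, rt; aq. KNaC4H4O6 work-up
Reagents that add atoms: trimethylaluminium, C[Al](C)C
Why: The phenol is carried as its dimethylaluminium phenoxide through a second Negishi carboalumination, and the resulting (E)-alkenylalane should undergo Pd(PPh3)4-catalysed alkenyl–allyl cross-coupling at the primary terminus of the allyl unit with retention of both alkene geometries, giving the 1,4-diene.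

Step 8
Reactants: 14 2-[(3E,6E)-3,7-dimethyl-9-(2,6,6-trimethylcyclohex-1-en-1-yl)nona-3,6-dien-1-yl]-4-[tri(propan-2-yl)silyloxy]phenol
Product: 15 (2R)-2-methyl-2-[(1E,3E)-4-methyl-6-(2,6,6-trimethylcyclohex-1-en-1-yl)hexa-1,3-dien-1-yl]-6-[tri(propan-2-yl)silyloxy]-3,4-dihydro-2H-chromene
Conditions: Pd(OCOCF3)2 (10 mol%), (R,R)-Bn-BOXAX (25 mol%), p-benzoquinone (3 equiv), CH2Cl2, rt
Reagents that add atoms: none
Why: The phenol binds the BOXAX complex of divalent palladium, the C2=C1' alkene is activated on the metal and intramolecular oxypalladation forms the O1–C2 bond in a 6-exo-trig closure with palladium on C1'; β-hydride elimination of a C2' hydrogen (the only β-hydrogens, since C2 is quaternary) then releases the (1E,3E)-diene, and zerovalent palladium is returned to divalent palladium by p-benzoquinone. The closest known reaction type is the enantioselective Wacker-type cyclisation of o-homoallylphenols bearing tri- or tetrasubstituted alkenes to 2-methyl-2-alkenylchromans with Pd(OCOCF3)2, a BOXAX ligand and benzoquinone. The C2 stereocentre is set in the oxypalladation by the C2-symmetric binaphthyl bis(oxazoline) ligand, which differentiates the enantiotopic faces of the (E)-alkene, the (R,R)-ligand being proposed for the 2R product. The new C1'=C2' bond should be E because the syn β-hydride elimination passes through the rotamer that keeps C3' away from the quaternary centre, while the C3'=C4' bond is a spectator and keeps its E geometry. Site selectivity for the proximal alkene over the distal trisubstituted and the tetrasubstituted ring alkene is secured by the two-carbon tether, which allows only the six-membered closure, and Markovnikov attack at the disubstituted carbon C2 excludes the 7-endo mode. The 4,4-disubstituted diene terminus disfavours the s-cis conformer, so cycloaddition of the product with benzoquinone should not compete.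

Step 9
Reactants: 15 (2R)-2-methyl-2-[(1E,3E)-4-methyl-6-(2,6,6-trimethylcyclohex-1-en-1-yl)hexa-1,3-dien-1-yl]-6-[tri(propan-2-yl)silyloxy]-3,4-dihydro-2H-chromene
Product: 16 (2R)-2-methyl-2-[(1E,3E)-4-methyl-6-(2,6,6-trimethylcyclohex-1-en-1-yl)hexa-1,3-dien-1-yl]-3,4-dihydro-2H-chromen-6-ol
Conditions: Bu4NF (1.1 equiv), AcOH (1.1 equiv), THF, 0 °C
Reagents that add atoms: none
Why: Fluoride-induced desilylation under acetic acid buffering should free the phenol without touching the acid-sensitive tertiary dienyl aryl ether, the diene or the C2 stereocentre.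

Compound list
1 | 6-hydroxy-3,4-dihydro-2H-chromen-2-one (6-hydroxydihydrocoumarin) | O=C1CCc2cc(O)ccc2O1 | starting material
2 | 6-[tri(propan-2-yl)silyloxy]-3,4-dihydro-2H-chromen-2-one | O=C1CCc2cc(O[Si](C(C)C)(C(C)C)C(C)C)ccc2O1 | intermediate
3 | 6-[tri(propan-2-yl)silyloxy]-3,4-dihydro-2H-chromen-2-ol (lactol, configuration at C2 not defined) | OC1CCc2cc(O[Si](C(C)C)(C(C)C)C(C)C)ccc2O1 | intermediate
4 | 3-{2-hydroxy-5-[tri(propan-2-yl)silyloxy]phenyl}propanal (open form of 3, not isolated) | O=CCCc1cc(O[Si](C(C)C)(C(C)C)C(C)C)ccc1O | intermediate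
5 | 2-(but-3-yn-1-yl)-4-[tri(propan-2-yl)silyloxy]phenol | C#CCCc1cc(O[Si](C(C)C)(C(C)C)C(C)C)ccc1O | intermediate
6 | 4-(2,6,6-trimethylcyclohex-1-en-1-yl)butan-2-one (dihydro-β-ionone) | CC(=O)CCC1=C(C)CCCC1(C)C | starting material
7 | diethyl 4-(2,6,6-trimethylcyclohex-1-en-1-yl)but-1-en-2-yl phosphate (not isolated) | C=C(CCC1=C(C)CCCC1(C)C)OP(=O)(OCC)OCC | intermediate
8 | 2-(but-3-yn-1-yl)-1,3,3-trimethylcyclohex-1-ene | C#CCCC1=C(C)CCCC1(C)C | intermediate
9 | dimethyl[(1E)-2-methyl-4-(2,6,6-trimethylcyclohex-1-en-1-yl)but-1-en-1-yl]alumane (not isolated) | C[Al](C)/C=C(\C)CCC1=C(C)CCCC1(C)C | intermediate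
10 | (2E)-3-methyl-5-(2,6,6-trimethylcyclohex-1-en-1-yl)pent-2-en-1-ol | OC/C=C(\C)CCC1=C(C)CCCC1(C)C | intermediate
11 | (2E)-3-methyl-5-(2,6,6-trimethylcyclohex-1-en-1-yl)pent-2-en-1-yl methanesulfonate (not isolated) | CS(=O)(=O)OC/C=C(\C)CCC1=C(C)CCCC1(C)C | intermediate
12 | 2-[(3E)-5-chloro-3-methylpent-3-en-1-yl]-1,3,3-trimethylcyclohex-1-ene | ClC/C=C(\C)CCC1=C(C)CCCC1(C)C | intermediate
13 | (E)-alkenyl(dimethyl)alane of 5 with the phenol as dimethylaluminium phenoxide (not isolated) | C[Al](C)/C=C(\C)CCc1cc(O[Si](C(C)C)(C(C)C)C(C)C)ccc1O[Al](C)C | intermediate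
14 | 2-[(3E,6E)-3,7-dimethyl-9-(2,6,6-trimethylcyclohex-1-en-1-yl)nona-3,6-dien-1-yl]-4-[tri(propan-2-yl)silyloxy]phenol | Oc1ccc(O[Si](C(C)C)(C(C)C)C(C)C)cc1CC/C(C)=C/C/C=C(\C)CCC1=C(C)CCCC1(C)C | intermediate
15 | (2R)-2-methyl-2-[(1E,3E)-4-methyl-6-(2,6,6-trimethylcyclohex-1-en-1-yl)hexa-1,3-dien-1-yl]-6-[tri(propan-2-yl)silyloxy]-3,4-dihydro-2H-chromene | CC1=C(CC/C(C)=C/C=C/[C@@]2(C)CCc3cc(O[Si](C(C)C)(C(C)C)C(C)C)ccc3O2)C(C)(C)CCC1 | intermediate
16 | (2R)-2-methyl-2-[(1E,3E)-4-methyl-6-(2,6,6-trimethylcyclohex-1-en-1-yl)hexa-1,3-dien-1-yl]-3,4-dihydro-2H-chromen-6-ol | CC1=C(CC/C(C)=C/C=C/[C@@]2(C)CCc3cc(O)ccc3O2)C(C)(C)CCC1 | target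

Total step count: 9.
Longest linear sequence: 6 steps (1 → 2 → 3 → 5 → 14 → 15 → 16, and equally 6 → 8 → 10 → 12 → 14 → 15 → 16).

Steps most likely to fail

Step 8. The oxypalladation may discriminate the alkene faces poorly. Palladium hydride may also re-add to the new diene and move the double bonds, or trifluoroacetic acid may ionise the tertiary dienyl aryl ether and erode the configuration at C2. The fallback sets out from 5 and 8 and returns at 15. The alkenylalane 13 from 5 is hydroxymethylated (n-BuLi, then (CH2O)n) to 2-[(3E)-5-hydroxy-3-methylpent-3-en-1-yl]-4-[tri(propan-2-yl)silyloxy]phenol F1. Both hydroxyls are converted with ClCO2Me and pyridine into the bis(methyl carbonate) F2, and pyrrolidine (1 equiv, CH2Cl2, 0 °C) cleaves the aryl carbonate selectively to the phenol allyl methyl carbonate F3. A Tsuji–Trost-type asymmetric allylic O-alkylation (Pd2(dba)3·CHCl3, the (R,R)-cyclohexane-1,2-diamine bis(2-diphenylphosphinobenzamide) ligand, AcOH, CH2Cl2, rt) closes the same O1–C2 bond through a π-allyl complex of palladium with a CH2 terminus. It should give (2R)-2-ethenyl-2-methyl-6-[tri(propan-2-yl)silyloxy]-3,4-dihydro-2H-chromene F4, the ligand antipode again being assigned by analogy. In parallel the alkenylalane 9 from 8 is quenched with I2 to 2-[(3E)-4-iodo-3-methylbut-3-en-1-yl]-1,3,3-trimethylcyclohex-1-ene F5. A ligand-free Heck reaction of F4 with F5 (Pd(OAc)2, Ag2CO3, DMF, 50 °C) then builds the (1E,3E)-diene and gives 15.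

Step 7. The dimethylaluminium chloride released in the coupling may promote C- or O-allylation of the electron-rich aluminium phenoxide by 12, and the phenoxide may slow the carboalumination. The fallback sets out from 5 and 10 and returns at 14. The alkenylalane 13 is quenched with I2 (THF, −30 °C) to 2-[(3E)-4-iodo-3-methylbut-3-en-1-yl]-4-[tri(propan-2-yl)silyloxy]phenol F6. Alcohol 10 is acetylated (Ac2O, pyridine) to (2E)-3-methyl-5-(2,6,6-trimethylcyclohex-1-en-1-yl)pent-2-en-1-yl acetate F7. A nickel-catalysed reductive cross-electrophile coupling of F6 with F7 (NiBr2·glyme, 4,4'-di-tert-butyl-2,2'-bipyridine, Zn dust, N,N-dimethylacetamide, rt) should then give 14 with no organoaluminium species or Lewis acid present when the C1'–C2' bond is formed.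

Step 3. Methanolic carbonate may cleave the aryl silyl ether, and the enolisable aldehyde 4 may self-condense before it is homologated. The fallback sets out from 3 and returns at 5. A Corey–Fuchs sequence is used: CBr4 and PPh3 (CH2Cl2, 0 °C) convert the lactol through its open form into 2-(4,4-dibromobut-3-en-1-yl)-4-[tri(propan-2-yl)silyloxy]phenol F8. Treatment with n-BuLi (3.2 equiv, THF, −78 °C → rt) and aqueous NH4Cl then gives 5 under aprotic conditions.

Further compounds
F1 | step 8 | 2-[(3E)-5-hydroxy-3-methylpent-3-en-1-yl]-4-[tri(propan-2-yl)silyloxy]phenol | OC/C=C(\C)CCc1cc(O[Si](C(C)C)(C(C)C)C(C)C)ccc1O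
F2 | step 8 | (2E)-5-{2-[(methoxycarbonyl)oxy]-5-[tri(propan-2-yl)silyloxy]phenyl}-3-methylpent-2-en-1-yl methyl carbonate | COC(=O)OC/C=C(\C)CCc1cc(O[Si](C(C)C)(C(C)C)C(C)C)ccc1OC(=O)OC
F3 | step 8 | (2E)-5-{2-hydroxy-5-[tri(propan-2-yl)silyloxy]phenyl}-3-methylpent-2-en-1-yl methyl carbonate | COC(=O)OC/C=C(\C)CCc1cc(O[Si](C(C)C)(C(C)C)C(C)C)ccc1O
F4 | step 8 | (2R)-2-ethenyl-2-methyl-6-[tri(propan-2-yl)silyloxy]-3,4-dihydro-2H-chromene | C=C[C@@]1(C)CCc2cc(O[Si](C(C)C)(C(C)C)C(C)C)ccc2O1
F5 | step 8 | 2-[(3E)-4-iodo-3-methylbut-3-en-1-yl]-1,3,3-trimethylcyclohex-1-ene | I/C=C(\C)CCC1=C(C)CCCC1(C)C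
F6 | step 7 | 2-[(3E)-4-iodo-3-methylbut-3-en-1-yl]-4-[tri(propan-2-yl)silyloxy]phenol | I/C=C(\C)CCc1cc(O[Si](C(C)C)(C(C)C)C(C)C)ccc1O
F7 | step 7 | (2E)-3-methyl-5-(2,6,6-trimethylcyclohex-1-en-1-yl)pent-2-en-1-yl acetate | CC(=O)OC/C=C(\C)CCC1=C(C)CCCC1(C)C
F8 | step 3 | 2-(4,4-dibromobut-3-en-1-yl)-4-[tri(propan-2-yl)silyloxy]phenol | BrC(Br)=CCCc1cc(O[Si](C(C)C)(C(C)C)C(C)C)ccc1O
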